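The route hinges on disconnecting C3–C4, the ring-A bond at the quaternary carbon. Since the C4 carboxyl (C19) stands axial on the same side of ring A as the C20 methyl on C10, an oxygen placed on C1 can reach C19, so a δ-lactone tying C19 to C1 is geometrically available. Heating the silyl ketene acetal of this lactone, which bears a vinyl group (C2–C3) on C1, triggers a [3,3] shift that at once forms C3–C4, closes ring A and copies the C1 configuration onto C4. The precursor lactone, with ring B still open, carries the C4 methyl, the C6–C8 arm on C5, and on C10 a methyl and a benzyloxymethyl group (C9).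

Key step: step 9

Remarks (labdane numbering C1–C20 is used for all intermediates)
- Precursor design: C9 is carried as a benzyl ether and C8 at the aldehyde level as a diethyl acetal. One hydrogenation then removes the benzyl group together with the ring-A alkene, and the arm needs no later redox change.
- The lactone is made with the C4 methyl trans to the C5 arm. This is immaterial because C4 is planar in the ketene acetal.
- Side chain: C11–C15 with the C13 methyl is a five-carbon unit. A six-carbon fragment from oxidative cleavage of citronellol would place the branch one carbon too far from C9. Methyl (R)-3-methylglutarate is used instead (acid end becomes C15, ester end C11, giving 13S).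
- Assumption: (S)-BINAP is taken to give the (S)-lactone in step 1 by analogy with cyclic enones; if the sense is opposite, (R)-BINAP is used.

Step 1
Reactants: 1 5,6-dihydro-2H-pyran-2-one; 2 (E)-2-(3,3-diethoxyprop-1-en-1-yl)-4,4,5,5-tetramethyl-1,3,2-dioxaborolane
Product: 3 (S)-4-[(E)-3,3-diethoxyprop-1-en-1-yl]oxan-2-one
Conditions: [Rh(cod)Cl]2 (cat.), (S)-BINAP, aq. KOH, dioxane/H2O, 60 °C
Reagents that add atoms: none
Why: Rhodium-catalysed asymmetric 1,4-addition of an alkenylboronate to an unsaturated lactone (Hayashi–Miyaura reaction) is an established reaction type for this acceptor, and the BINAP-bound alkenylrhodium species should select one enantioface of the enoate and so set C5.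

Step 2
Reactants: 3 (S)-4-[(E)-3,3-diethoxyprop-1-en-1-yl]oxan-2-one
Product: 4 (S)-4-(3,3-diethoxypropyl)oxan-2-one
Conditions: H2 (1 atm), Pd/C, EtOAc, rt
Reagents that add atoms: none
Why: Catalytic hydrogenation saturates the only C=C (C6=C7) while lactone and acetal are inert and C5 is not touched.

Step 3
Reactants: 4 (S)-4-(3,3-diethoxypropyl)oxan-2-one
Product: 5 (3R,4S)-4-(3,3-diethoxypropyl)-3-methyloxan-2-one
Conditions: LDA, THF, −78 °C; MeI
Reagents that add atoms: iodomethane CI
Why: Lactone enolate alkylation at the only α-position (C10) brings in C20, the methyl entering anti to the C5 arm, although this centre is enolised again in step 4.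

Step 4
Reactants: 5 (3R,4S)-4-(3,3-diethoxypropyl)-3-methyloxan-2-one
Product: 6 (3S,4S)-3-[(benzyloxy)methyl]-4-(3,3-diethoxypropyl)-3-methyloxan-2-one
Conditions: LDA, THF/DMPU, −78 °C; BnOCH2Cl, −78 → −20 °C
Reagents that add atoms: benzyl chloromethyl ether ClCOCc1ccccc1
Why: Alkylation of the tetrasubstituted lactone enolate builds quaternary C10; A(1,2) strain holds the C5 arm pseudo-axial, so the chloromethyl ether should attack the opposite face and place CH2OBn (C9) trans to the arm and C20 cis to it.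

Step 5
Reactants: 6 (3S,4S)-3-[(benzyloxy)methyl]-4-(3,3-diethoxypropyl)-3-methyloxan-2-one
Product: 7 (3S,4S)-3-[(benzyloxy)methyl]-4-(3,3-diethoxypropyl)-3-methyloxan-2-ol (lactol, anomer mixture)
Conditions: DIBAL-H, CH2Cl2, −78 °C; Rochelle salt
Reagents that add atoms: none
Why: Partial reduction of a lactone with DIBAL-H stops at the lactol because the tetrahedral aluminate survives at −78 °C, and acetal and benzyl ether are not reduced.

Step 6
Reactants: 7 (3S,4S)-3-[(benzyloxy)methyl]-4-(3,3-diethoxypropyl)-3-methyloxan-2-ol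
Product: 8 (3S,4S,5R)-4-[(benzyloxy)methyl]-3-(3,3-diethoxypropyl)-4-methylhept-6-ene-1,5-diol
Conditions: vinylMgBr (3 equiv), MgBr2·OEt2, CH2Cl2/THF, −78 → 0 °C
Reagents that add atoms: vinylmagnesium bromide C=C[Mg]Br
Why: Grignard addition to the open aldehyde form of the lactol; the Cram chelate between C1=O and the C9 benzyl ether and the Felkin–Anh model both direct attack past the C20 methyl and anti to the C5 branch, which should give the C1 carbinol that places vinyl cis to C9 in the later lactone.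

Step 7
Reactants: 8 (3S,4S,5R)-4-[(benzyloxy)methyl]-3-(3,3-diethoxypropyl)-4-methylhept-6-ene-1,5-diol
Product: 10 (4S,5S,6R)-5-[(benzyloxy)methyl]-4-(3,3-diethoxypropyl)-5-methyl-6-vinyloxan-2-one, via lactol 9 (not isolated)
Conditions: TEMPO (cat.), PhI(OAc)2, CH2Cl2, rt
Reagents that add atoms: none
Why: TEMPO-mediated oxidative lactonisation of a 1,5-diol: the unhindered primary C19 alcohol is oxidised first, the aldehyde is captured by the C1 hydroxyl as lactol 9 and oxidised on to the δ-lactone, while the hindered allylic alcohol is otherwise spared.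

Step 8
Reactants: 10 (4S,5S,6R)-5-[(benzyloxy)methyl]-4-(3,3-diethoxypropyl)-5-methyl-6-vinyloxan-2-one
Product: 11 (3S,4S,5S,6R)-5-[(benzyloxy)methyl]-4-(3,3-diethoxypropyl)-3,5-dimethyl-6-vinyloxan-2-one
Conditions: LDA, THF, −78 °C; MeI, −78 °C
Reagents that add atoms: iodomethane CI
Why: Enolate methylation at C4, the only enolisable position, introduces C18 anti to the C5 arm; the mixture is kept at −78 °C so the lithium enolate does not rearrange, and the C4 configuration is erased in step 9.

Step 9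
Reactants: 11 (3S,4S,5S,6R)-5-[(benzyloxy)methyl]-4-(3,3-diethoxypropyl)-3,5-dimethyl-6-vinyloxan-2-one
Product: 14 (1S,5S,6R)-5-[(benzyloxy)methyl]-6-(3,3-diethoxypropyl)-1,5-dimethylcyclohex-3-ene-1-carboxylic acid, via silyl ketene acetal 12 (not isolated), via trimethylsilyl ester 13 (not isolated)
Conditions: LDA, TMSCl/Et3N, THF/DMPU, −78 °C → rt; toluene, 100 °C; H2O/THF, pH 5
Reagents that add atoms: none
Why: LDA removes the only α-hydrogen (C4–H) and the enolate is O-silylated to the cyclic silyl ketene acetal 12, whose geometry is fixed by the ring; on heating, 12 undergoes a [3,3] sigmatropic shift through a boat-like, bicyclo[2.2.2]octane-type transition state in which the axial C1 vinyl reaches over C4, so C3–C4 forms as C1–O breaks to give silyl ester 13, hydrolysed to 14 on work-up. The closest known reaction type is the Ireland–Claisen ring contraction of 6-alkenyl δ-lactone silyl ketene acetals to cyclohex-3-enecarboxylic acids. Ring A is closed as a six-membered carbocycle in a pericyclic mode, the new bond being delivered intramolecularly and suprafacially to the face that carries the vinyl group, with ring B still open. The one new stereocentre, C4, is controlled by the C1 carbinol configuration (vinyl cis to the C9 benzyloxymethyl group): C3 adds on the vinyl face and C19 stays on the face formerly bridged by the lactone oxygen, which is the face of the C20 methyl and the C5 arm, the axial position of the later decalin. The step needs clean enolisation and O-silylation at C4 and rearrangement in preference to elimination or C-silylation; this is secured by the single enolisable site (C9 is an ether, C8 an acetal), by trapping with TMSCl present at −78 °C, and by a reactive conformer in which only the vinyl group and the C20 methyl are axial.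

Step 10
Reactants: 14 (1S,5S,6R)-5-[(benzyloxy)methyl]-6-(3,3-diethoxypropyl)-1,5-dimethylcyclohex-3-ene-1-carboxylic acid
Product: 15 2-(trimethylsilyl)ethyl (1S,5S,6R)-5-[(benzyloxy)methyl]-6-(3,3-diethoxypropyl)-1,5-dimethylcyclohex-3-ene-1-carboxylate
Conditions: Me3SiCH2CH2OH, PPh3, DIAD, THF, 0 °C → rt
Reagents that add atoms: 2-(trimethylsilyl)ethanol C[Si](C)(C)CCO
Why: In a Mitsunobu esterification the hindered carboxylate is the nucleophile at the primary carbon of the activated alcohol, so shielding of C19 does not matter, and the neutral conditions spare the acetal.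

Step 11
Reactants: 15 2-(trimethylsilyl)ethyl (1S,5S,6R)-5-[(benzyloxy)methyl]-6-(3,3-diethoxypropyl)-1,5-dimethylcyclohex-3-ene-1-carboxylate
Product: 16 2-(trimethylsilyl)ethyl (1S,2R,3S)-2-(3,3-diethoxypropyl)-3-(hydroxymethyl)-1,3-dimethylcyclohexane-1-carboxylate
Conditions: H2 (1 atm), Pd(OH)2/C, EtOH, rt
Reagents that add atoms: none
Why: One catalytic hydrogenation saturates the cis-disubstituted C1=C2 alkene and hydrogenolyses the C9 benzyl ether; the silylethyl ester is inert and acetal exchange in ethanol is degenerate.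

Step 12
Reactants: 16 2-(trimethylsilyl)ethyl (1S,2R,3S)-2-(3,3-diethoxypropyl)-3-(hydroxymethyl)-1,3-dimethylcyclohexane-1-carboxylate
Product: 17 2-(trimethylsilyl)ethyl (1S,2R,3S)-2-(3,3-diethoxypropyl)-3-formyl-1,3-dimethylcyclohexane-1-carboxylate
Conditions: Dess–Martin periodinane, NaHCO3, CH2Cl2, rt
Reagents that add atoms: none
Why: Dess–Martin oxidation converts the neopentyl primary alcohol into the non-enolisable C9 aldehyde, and the buffer protects the acetal.

Step 13
Reactants: 18 methyl (R)-3-methylglutarate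
Product: 19 methyl (R)-5-hydroxy-3-methylpentanoate
Conditions: BH3·SMe2, THF, 0 °C → rt; MeOH
Reagents that add atoms: none
Why: Borane reduces a carboxylic acid chemoselectively in the presence of a methyl ester, and the stereocentre (β to both carbonyls) is not involved.

Step 14
Reactants: 19 methyl (R)-5-hydroxy-3-methylpentanoate
Product: 20 methyl (R)-5-[(tert-butyldiphenylsilyl)oxy]-3-methylpentanoate
Conditions: TBDPSCl, imidazole, CH2Cl2, rt
Reagents that add atoms: tert-butyl(chloro)diphenylsilane CC(C)(C)[Si](Cl)(c1ccccc1)c1ccccc1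
Why: Silylation of the primary alcohol (the future C15 oxygen) is routine and prevents lactonisation of the hydroxy ester.

Step 15
Reactants: 20 methyl (R)-5-[(tert-butyldiphenylsilyl)oxy]-3-methylpentanoate
Product: 21 (S)-5-[(tert-butyldiphenylsilyl)oxy]-3-methylpentan-1-ol
Conditions: LiBH4, THF/MeOH, 0 °C → rt
Reagents that add atoms: none
Why: Lithium borohydride reduces the ester to the primary alcohol (C11) without touching the silyl ether.

Step 16
Reactants: 21 (S)-5-[(tert-butyldiphenylsilyl)oxy]-3-methylpentan-1-ol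
Product: 22 (R)-[(5-bromo-3-methylpentyl)oxy](tert-butyl)diphenylsilane
Conditions: CBr4, PPh3, CH2Cl2, 0 °C
Reagents that add atoms: tetrabromomethane BrC(Br)(Br)Br
Why: The Appel reaction converts the primary alcohol into the bromide under neutral conditions, remote from the stereocentre.

Step 17
Reactants: 17 2-(trimethylsilyl)ethyl (1S,2R,3S)-2-(3,3-diethoxypropyl)-3-formyl-1,3-dimethylcyclohexane-1-carboxylate; 22 (R)-[(5-bromo-3-methylpentyl)oxy](tert-butyl)diphenylsilane
Product: 25 2-(trimethylsilyl)ethyl (1S,2R,3S)-3-[(1RS,4S)-6-[(tert-butyldiphenylsilyl)oxy]-1-hydroxy-4-methylhexyl]-1,3-dimethyl-2-(3-oxopropyl)cyclohexane-1-carboxylate, via Grignard reagent 23 (not isolated), via acetal carbinol 24 (not isolated)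
Conditions: 22, Mg, THF, 40 °C; then 17, THF, −78 → 0 °C; then 1 M HCl, THF, rt
Reagents that add atoms: water O
Why: Grignard addition to the non-enolisable C9 aldehyde forms C9–C11 (the shielded C19 ester does not compete), the acidic work-up hydrolyses the diethyl acetal to the C8 aldehyde, and the C9 carbinol configuration is of no consequence because C9 becomes a radical in step 20.

Step 18
Reactants: 25 2-(trimethylsilyl)ethyl (1S,2R,3S)-3-[(1RS,4S)-6-[(tert-butyldiphenylsilyl)oxy]-1-hydroxy-4-methylhexyl]-1,3-dimethyl-2-(3-oxopropyl)cyclohexane-1-carboxylate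
Product: 26 2-(trimethylsilyl)ethyl (1S,2R,3S)-2-(but-3-yn-1-yl)-3-[(1RS,4S)-6-[(tert-butyldiphenylsilyl)oxy]-1-hydroxy-4-methylhexyl]-1,3-dimethylcyclohexane-1-carboxylate
Conditions: dimethyl (1-diazo-2-oxopropyl)phosphonate, K2CO3, MeOH, 0 °C → rt
Reagents that add atoms: dimethyl (1-diazo-2-oxopropyl)phosphonate COP(=O)(OC)C(=[N+]=[N-])C(C)=O
Why: Seyferth–Gilbert homologation with the Ohira–Bestmann reagent turns the C8 aldehyde into the terminal alkyne (C8≡C17) under mild carbonate conditions that tolerate the free secondary alcohol and the hindered ester.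

Step 19
Reactants: 26 2-(trimethylsilyl)ethyl (1S,2R,3S)-2-(but-3-yn-1-yl)-3-[(1RS,4S)-6-[(tert-butyldiphenylsilyl)oxy]-1-hydroxy-4-methylhexyl]-1,3-dimethylcyclohexane-1-carboxylate
Product: 27 2-(trimethylsilyl)ethyl (1S,2R,3S)-2-(but-3-yn-1-yl)-3-[(1RS,4S)-6-[(tert-butyldiphenylsilyl)oxy]-4-methyl-1-{[(methylsulfanyl)carbonothioyl]oxy}hexyl]-1,3-dimethylcyclohexane-1-carboxylate
Conditions: KHMDS (1.05 equiv), THF, −78 °C; CS2; MeI, −78 → 0 °C
Reagents that add atoms: carbon disulfide S=C=S; iodomethane CI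
Why: Xanthate formation (alkoxide plus CS2, then S-methylation) works for hindered secondary alcohols, and one equivalent of base deprotonates the alcohol in preference to the far less acidic alkyne.

Step 20
Reactants: 27 2-(trimethylsilyl)ethyl (1S,2R,3S)-2-(but-3-yn-1-yl)-3-[(1RS,4S)-6-[(tert-butyldiphenylsilyl)oxy]-4-methyl-1-{[(methylsulfanyl)carbonothioyl]oxy}hexyl]-1,3-dimethylcyclohexane-1-carboxylate
Product: 28 2-(trimethylsilyl)ethyl (4S,5R,9S,10R,13S)-15-[(tert-butyldiphenylsilyl)oxy]labd-8(17)-en-19-oate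
Conditions: Bu3SnH, AIBN (cat.), toluene (0.005 M), 110 °C, syringe pump
Reagents that add atoms: none
Why: Barton–McCombie generation of the C9 radical is followed by 6-exo-dig radical cyclisation onto the unhindered alkyne carbon C8 and reduction of the vinyl radical to the exocyclic methylene; a chair-like closure on the trans-diequatorial C9/C6 substituents of ring A with the C11 chain pseudo-equatorial should give 9α-H.

Step 21
Reactants: 28 2-(trimethylsilyl)ethyl (4S,5R,9S,10R,13S)-15-[(tert-butyldiphenylsilyl)oxy]labd-8(17)-en-19-oate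
Product: 29 (4S,5R,9S,10R,13S)-15-hydroxylabd-8(17)-en-19-oic acid (imbricatolic acid)
Conditions: TBAF, THF, rt → 45 °C; aq. NH4Cl
Reagents that add atoms: none
Why: Fluoride cleaves the silylethyl ester by β-elimination (no attack at the shielded carbonyl is needed) and removes the silyl ether in the same operation.

Step 22
Reactants: 29 (4S,5R,9S,10R,13S)-15-hydroxylabd-8(17)-en-19-oic acid
Product: 30 (4S,5R,9S,10R,13S)-15-(formyloxy)labd-8(17)-en-19-oic acid (target)
Conditions: HCO2Ac, pyridine, CH2Cl2, 0 °C; aqueous work-up (pH 4)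
Reagents that add atoms: acetic formic anhydride CC(=O)OC=O
Why: O-Formylation with acetic formic anhydride is fast at the primary C15 alcohol under non-acidic conditions that spare the exocyclic alkene, and any mixed anhydride of the hindered C19 acid should hydrolyse on work-up.

Compound list
1 | 5,6-dihydro-2H-pyran-2-one | O=C1C=CCCO1 | starting material
2 | (E)-2-(3,3-diethoxyprop-1-en-1-yl)-4,4,5,5-tetramethyl-1,3,2-dioxaborolane | CCOC(OCC)/C=C/B1OC(C)(C)C(C)(C)O1 | starting material
3 | (S)-4-[(E)-3,3-diethoxyprop-1-en-1-yl]oxan-2-one | O=C1C[C@@H](/C=C/C(OCC)OCC)CCO1 | intermediate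
4 | (S)-4-(3,3-diethoxypropyl)oxan-2-one | O=C1C[C@@H](CCC(OCC)OCC)CCO1 | intermediate
5 | (3R,4S)-4-(3,3-diethoxypropyl)-3-methyloxan-2-one (methyl trans to the arm) | O=C1[C@H](C)[C@@H](CCC(OCC)OCC)CCO1 | intermediate
6 | (3S,4S)-3-[(benzyloxy)methyl]-4-(3,3-diethoxypropyl)-3-methyloxan-2-one (CH2OBn trans to the arm) | O=C1[C@](C)(COCc2ccccc2)[C@@H](CCC(OCC)OCC)CCO1 | intermediate
7 | (3S,4S)-3-[(benzyloxy)methyl]-4-(3,3-diethoxypropyl)-3-methyloxan-2-ol (anomer mixture) | OC1[C@](C)(COCc2ccccc2)[C@@H](CCC(OCC)OCC)CCO1 | intermediate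
8 | (3S,4S,5R)-4-[(benzyloxy)methyl]-3-(3,3-diethoxypropyl)-4-methylhept-6-ene-1,5-diol | C=C[C@@H](O)[C@](C)(COCc1ccccc1)[C@H](CCO)CCC(OCC)OCC | intermediate
9 | (4S,5S,6R)-5-[(benzyloxy)methyl]-4-(3,3-diethoxypropyl)-5-methyl-6-vinyloxan-2-ol (lactol, not isolated) | OC1C[C@H](CCC(OCC)OCC)[C@@](C)(COCc2ccccc2)[C@@H](C=C)O1 | intermediate
10 | (4S,5S,6R)-5-[(benzyloxy)methyl]-4-(3,3-diethoxypropyl)-5-methyl-6-vinyloxan-2-one | O=C1C[C@H](CCC(OCC)OCC)[C@@](C)(COCc2ccccc2)[C@@H](C=C)O1 | intermediate
11 | (3S,4S,5S,6R)-5-[(benzyloxy)methyl]-4-(3,3-diethoxypropyl)-3,5-dimethyl-6-vinyloxan-2-one (precursor of the key step) | O=C1[C@@H](C)[C@H](CCC(OCC)OCC)[C@@](C)(COCc2ccccc2)[C@@H](C=C)O1 | intermediate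
12 | trimethylsilyl ketene acetal of 11 (C19(OSiMe3)=C4; C5, C10, C1 unchanged; not isolated) | C[Si](C)(C)OC1=C(C)[C@H](CCC(OCC)OCC)[C@@](C)(COCc2ccccc2)[C@@H](C=C)O1 | intermediate
13 | trimethylsilyl ester of acid 14 (not isolated) | C[Si](C)(C)OC(=O)[C@@]1(C)CC=C[C@](C)(COCc2ccccc2)[C@H]1CCC(OCC)OCC | intermediate
14 | (1S,5S,6R)-5-[(benzyloxy)methyl]-6-(3,3-diethoxypropyl)-1,5-dimethylcyclohex-3-ene-1-carboxylic acid (product of the key step) | OC(=O)[C@@]1(C)CC=C[C@](C)(COCc2ccccc2)[C@H]1CCC(OCC)OCC | intermediate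
15 | 2-(trimethylsilyl)ethyl (1S,5S,6R)-5-[(benzyloxy)methyl]-6-(3,3-diethoxypropyl)-1,5-dimethylcyclohex-3-ene-1-carboxylate | C[Si](C)(C)CCOC(=O)[C@@]1(C)CC=C[C@](C)(COCc2ccccc2)[C@H]1CCC(OCC)OCC | intermediate
16 | 2-(trimethylsilyl)ethyl (1S,2R,3S)-2-(3,3-diethoxypropyl)-3-(hydroxymethyl)-1,3-dimethylcyclohexane-1-carboxylate | C[Si](C)(C)CCOC(=O)[C@@]1(C)CCC[C@](C)(CO)[C@H]1CCC(OCC)OCC | intermediate
17 | 2-(trimethylsilyl)ethyl (1S,2R,3S)-2-(3,3-diethoxypropyl)-3-formyl-1,3-dimethylcyclohexane-1-carboxylate | C[Si](C)(C)CCOC(=O)[C@@]1(C)CCC[C@](C)(C=O)[C@H]1CCC(OCC)OCC | intermediate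
18 | methyl (R)-3-methylglutarate [(R)-5-methoxy-3-methyl-5-oxopentanoic acid] | COC(=O)C[C@H](C)CC(=O)O | starting material
19 | methyl (R)-5-hydroxy-3-methylpentanoate | COC(=O)C[C@H](C)CCO | intermediate
20 | methyl (R)-5-[(tert-butyldiphenylsilyl)oxy]-3-methylpentanoate | COC(=O)C[C@H](C)CCO[Si](c1ccccc1)(c1ccccc1)C(C)(C)C | intermediate
21 | (S)-5-[(tert-butyldiphenylsilyl)oxy]-3-methylpentan-1-ol | OCC[C@H](C)CCO[Si](c1ccccc1)(c1ccccc1)C(C)(C)C | intermediate
22 | (R)-[(5-bromo-3-methylpentyl)oxy](tert-butyl)diphenylsilane | BrCC[C@H](C)CCO[Si](c1ccccc1)(c1ccccc1)C(C)(C)C | intermediate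
23 | Grignard reagent of 22, (R)-{5-[(tert-butyldiphenylsilyl)oxy]-3-methylpentyl}magnesium bromide (not isolated) | Br[Mg]CC[C@H](C)CCO[Si](c1ccccc1)(c1ccccc1)C(C)(C)C | intermediate
24 | 2-(trimethylsilyl)ethyl (1S,2R,3S)-3-[(1RS,4S)-6-[(tert-butyldiphenylsilyl)oxy]-1-hydroxy-4-methylhexyl]-2-(3,3-diethoxypropyl)-1,3-dimethylcyclohexane-1-carboxylate (not isolated) | C[Si](C)(C)CCOC(=O)[C@@]1(C)CCC[C@](C)(C(O)CC[C@H](C)CCO[Si](c2ccccc2)(c2ccccc2)C(C)(C)C)[C@H]1CCC(OCC)OCC | intermediate
25 | 2-(trimethylsilyl)ethyl (1S,2R,3S)-3-[(1RS,4S)-6-[(tert-butyldiphenylsilyl)oxy]-1-hydroxy-4-methylhexyl]-1,3-dimethyl-2-(3-oxopropyl)cyclohexane-1-carboxylate | C[Si](C)(C)CCOC(=O)[C@@]1(C)CCC[C@](C)(C(O)CC[C@H](C)CCO[Si](c2ccccc2)(c2ccccc2)C(C)(C)C)[C@H]1CCC=O | intermediate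
26 | 2-(trimethylsilyl)ethyl (1S,2R,3S)-2-(but-3-yn-1-yl)-3-[(1RS,4S)-6-[(tert-butyldiphenylsilyl)oxy]-1-hydroxy-4-methylhexyl]-1,3-dimethylcyclohexane-1-carboxylate | C[Si](C)(C)CCOC(=O)[C@@]1(C)CCC[C@](C)(C(O)CC[C@H](C)CCO[Si](c2ccccc2)(c2ccccc2)C(C)(C)C)[C@H]1CCC#C | intermediate
27 | S-methyl xanthate of 26 at the C9 oxygen | C[Si](C)(C)CCOC(=O)[C@@]1(C)CCC[C@](C)(C(OC(=S)SC)CC[C@H](C)CCO[Si](c2ccccc2)(c2ccccc2)C(C)(C)C)[C@H]1CCC#C | intermediate
28 | 2-(trimethylsilyl)ethyl (4S,5R,9S,10R,13S)-15-[(tert-butyldiphenylsilyl)oxy]labd-8(17)-en-19-oate | C=C1CC[C@@H]2[C@](C)(CCC[C@]2(C)C(=O)OCC[Si](C)(C)C)[C@H]1CC[C@H](C)CCO[Si](c1ccccc1)(c1ccccc1)C(C)(C)C | intermediate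
29 | (4S,5R,9S,10R,13S)-15-hydroxylabd-8(17)-en-19-oic acid | C=C1CC[C@@H]2[C@](C)(CCC[C@]2(C)C(=O)O)[C@H]1CC[C@H](C)CCO | intermediate
30 | (4S,5R,9S,10R,13S)-15-(formyloxy)labd-8(17)-en-19-oic acid (CNP0494097.1) | C=C1CC[C@@H]2[C@](C)(CCC[C@]2(C)C(=O)O)[C@H]1CC[C@H](C)CCOC=O | target

Step count and risks

Total: 22 steps. Longest linear sequence: 18 steps (steps 1–12 and 17–22); the side-chain bromide takes 4 steps (13–16).

Steps most likely to fail:

1. Step 9 (key step). What may go wrong: deprotonation or O-silylation at the hindered tertiary C4–H may be incomplete, or the tetrasubstituted ketene acetal may fragment by elimination before it reaches the crowded boat transition state. Fallback: set out from lactone 10, which lacks the C4 methyl. Under the conditions of step 9 it should form the silyl ketene acetal F1, which has a less crowded secondary ketene-acetal carbon. F1 should rearrange to the trimethylsilyl ester F2, and hydrolysis gives the des-methyl acid F3 (C4–H, carboxyl cis to the C20 methyl). Mitsunobu esterification as in step 10 gives the des-methyl 2-(trimethylsilyl)ethyl ester F4. LDA and MeI then methylate its ester enolate from the face opposite the C5 arm and the C20 methyl. C18 is thus introduced by alkylation after ring closure and is not carried through the rearrangement. The fallback comes back to the route at ester 15.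

2. Step 20. What may go wrong: hydrogen transfer to the C9 radical before ring closure (from the stannane, or from the propargylic C7–H by 1,5-shift), and incomplete facial control at C9. Fallback: set out from hydroxy aldehyde 25. Dess–Martin oxidation gives the keto aldehyde F5. Intramolecular McMurry coupling (TiCl3, Zn–Cu, DME, reflux) closes ring B as the 17-nor-8-ene F6. Hydroboration–oxidation (BH3·THF; NaOH, H2O2) from the α-face, away from the axial C20 methyl, gives the 8α-alcohol F7 with 9α-H. Dess–Martin oxidation gives the 17-nor-8-ketone F8, in which C9 can be equilibrated (NaOMe, MeOH) to the equatorial side chain. Wittig methylenation (Ph3P=CH2, THF, reflux) comes back to the route at 28.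

3. Step 6. What may go wrong: poor facial selectivity at C1, because the magnesium alkoxide released on lactol opening competes with the C9 benzyl ether for the metal and blurs the chelate. Fallback: set out from lactone 6. LiAlH4 gives the diol F9. The unhindered C19 hydroxyl is silylated selectively (TBDPSCl, imidazole) to the silyl ether F10. Dess–Martin oxidation of the neopentyl C1 alcohol gives the aldehyde F11. Precomplexation with MgBr2·OEt2 in CH2Cl2 at −78 °C and addition of vinylmagnesium bromide should give the allylic alcohol F12 through a six-membered chelate that involves only the C9 benzyl ether. TBAF removes the silyl group and comes back to the route at diol 8.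

Further compounds
F1 | step 9 | trimethylsilyl ketene acetal of lactone 10 | C[Si](C)(C)OC1=C[C@H](CCC(OCC)OCC)[C@@](C)(COCc2ccccc2)[C@@H](C=C)O1
F2 | step 9 | trimethylsilyl ester of the des-methyl acid | C[Si](C)(C)OC(=O)[C@H]1CC=C[C@](C)(COCc2ccccc2)[C@H]1CCC(OCC)OCC
F3 | step 9 | 5-[(benzyloxy)methyl]-6-(3,3-diethoxypropyl)-5-methylcyclohex-3-ene-1-carboxylic acid (des-methyl acid, C4–H α, carboxyl cis to the C20 methyl) | OC(=O)[C@H]1CC=C[C@](C)(COCc2ccccc2)[C@H]1CCC(OCC)OCC
F4 | step 9 | 2-(trimethylsilyl)ethyl ester of the des-methyl acid | C[Si](C)(C)CCOC(=O)[C@H]1CC=C[C@](C)(COCc2ccccc2)[C@H]1CCC(OCC)OCC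
F5 | step 20 | keto aldehyde (C9 ketone, C8 aldehyde) from 25 | C[Si](C)(C)CCOC(=O)[C@@]1(C)CCC[C@](C)(C(=O)CC[C@H](C)CCO[Si](c2ccccc2)(c2ccccc2)C(C)(C)C)[C@H]1CCC=O
F6 | step 20 | 2-(trimethylsilyl)ethyl 15-[(tert-butyldiphenylsilyl)oxy]-17-norlabd-8-en-19-oate | C1=C(CC[C@H](C)CCO[Si](c3ccccc3)(c3ccccc3)C(C)(C)C)[C@@]2(C)CCC[C@](C)(C(=O)OCC[Si](C)(C)C)[C@@H]2CC1
F7 | step 20 | 2-(trimethylsilyl)ethyl 15-[(tert-butyldiphenylsilyl)oxy]-8α-hydroxy-17-norlabdan-19-oate (9α-H) | O[C@@H]1CC[C@@H]2[C@](C)(CCC[C@]2(C)C(=O)OCC[Si](C)(C)C)[C@H]1CC[C@H](C)CCO[Si](c1ccccc1)(c1ccccc1)C(C)(C)C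
F8 | step 20 | 2-(trimethylsilyl)ethyl 15-[(tert-butyldiphenylsilyl)oxy]-8-oxo-17-norlabdan-19-oate (9α-H) | O=C1CC[C@@H]2[C@](C)(CCC[C@]2(C)C(=O)OCC[Si](C)(C)C)[C@H]1CC[C@H](C)CCO[Si](c1ccccc1)(c1ccccc1)C(C)(C)C
F9 | step 6 | 2-[(benzyloxy)methyl]-3-(3,3-diethoxypropyl)-2-methylpentane-1,5-diol (C5 and C10 as in 6) | OC[C@](C)(COCc1ccccc1)[C@H](CCO)CCC(OCC)OCC
F10 | step 6 | C19 mono-tert-butyldiphenylsilyl ether of the diol | OC[C@](C)(COCc1ccccc1)[C@H](CCO[Si](c1ccccc1)(c1ccccc1)C(C)(C)C)CCC(OCC)OCC
F11 | step 6 | C1 aldehyde with C19 silyl ether | O=C[C@](C)(COCc1ccccc1)[C@H](CCO[Si](c1ccccc1)(c1ccccc1)C(C)(C)C)CCC(OCC)OCC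
F12 | step 6 | C19 tert-butyldiphenylsilyl ether of diol 8 | C=C[C@@H](O)[C@](C)(COCc1ccccc1)[C@H](CCO[Si](c1ccccc1)(c1ccccc1)C(C)(C)C)CCC(OCC)OCC
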